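How much L stands in the flask at 2.5 min, with 1.40 mM of Q on 0.0020 M of X, and which change to Q brings more?

| flask | X | Q | remark | time |
|---|---|---|---|---|
| Sunday's | 0.0020 M | 0.70 mM | run made earlier |  |
| Tuesday's | 0.0020 M | 2.8 mM | run made earlier |  |
| flask | 0.0020 M | 1.40 mM |  | 2.5 min |

| run | time / min | L / % | X / % |
|---|---|---|---|
| Sunday's | 0.417 | 1 | 78 |
| Sunday's | 0.833 | 7 | 61 |
| Sunday's | 1.33 | 19 | 46 |
| Sunday's | 1.50 | 21 | 40 |
| Sunday's | 2.00 | 30 | 31 |
| Sunday's | 2.50 | 32 | 23 |
| Sunday's | 3.00 | 34 | 17 |
| Tuesday's | 0.417 | 0 | 77 |
| Tuesday's | 0.833 | 10 | 58 |
| Tuesday's | 1.33 | 19 | 46 |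
| Tuesday's | 1.50 | 24 | 39 |
| Tuesday's | 2.00 | 30 | 31 |
| Tuesday's | 2.50 | 41 | 21 |
| Tuesday's | 3.00 | 53 | 15 |

(standard deviation of a reading: 1.5 percentage points)

- solid, in amounts per volume of the solution: Q
- at the start none of Q is in solution

- the L standing at 2.5 min, as a percentage of the X charged
- the change that raises the amount of L at 2.5 min, in percent of the X charged most ("none" if none brings more than 2 percentage points) (theta / beta / none)
- amount of L at 2.5 min, in percent of the X charged, after theta

- theta: doubling the solubility of Q, all else as stated
- beta: doubling the dissolution coefficient of Q, all else as stated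

At 2.00 min, both runs read 31% of X and 30% of L, although their charges of Q differ. What X and L leave missing from the balance we call Z, a form standing between them, and we suppose that Z reacts with dissolved Q, which we call G. The concentration of G then sets the order: while solid Q holds G steady, L forms first order in Z, which is the pseudo-first-order case. So we define k′, the rate of L per unit of Z. Tuesday's readings from 1.50 min to 3.00 min give 0.560 /min.

Our first estimate for the flask is simply Tuesday's 41%. But that is a single reading with a scatter of 1.5 percentage points. Stepping instead from Tuesday's reading at 2.00 min with k′, which did not use that reading, gives 40.9%.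

The objection is that k′ holds only while G holds. Sunday's charge equals 35.0% of the X, and over its last minute Sunday's k′ reads 0.0909 /min, far less than Tuesday's. We cannot place the start of that fall closely: at 1.50 min Sunday's L reads 21% against Tuesday's 24%, a gap of 3 points against a scatter of 1.5 points on each reading. The flask's charge of Q equals 70.0% of the X, so at Tuesday's 41% of L it holds 29 points of Q not in L, more than the 5 points in Sunday's run at 2.00 min. Part of that Q stands as G and not as solid, so the margin is smaller than it looks, but we keep about 41%. If G follows the solubility, doubling the solubility takes k′ to 1.12 /min. We have no reading of how far doubling the dissolution coefficient raises G, so our choice of theta is a judgement and not a reckoning.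

The forecast says 41%, theta and 54%, holding that the flask's Q “isn't exhausted by 2.5 min”.

The flask gives 42.7%. Theta adds 9.7 points, more than the 6.8 points from beta, and reaches 52.5%.

    G + Z → L (k = 24.0 /M/s)
    Q ⇌ G, rate k2*(cs2 - [G]) while solid is left; crystals form when [G] > cs2 (solubility = 0.720 mM, k = 0.0230 /s)
    X → Z (k = 0.0100 /s)

Left until 4.0 min, the neighbouring flask tests k′ further. The neighbour reads 62.4% of L, up from 42.7% at 2.50 min, while Z goes from 34.9% to 28.5%, so on the mean Z its k′ over that stretch is 0.413 /min, less than 0.560 /min. Its solid Q stands at 0% of its charge, and its G at 1.52 × 10⁻⁴ M, against 4.08 × 10⁻⁴ M in the flask at 2.50 min. Taken in proportion to G, k′ there is 0.209 /min. Of the charged Q, 11% is still there.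

(The numbers in the tables come from a simulation from invented constants, noise included.)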